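**Plan**
- Retrosynthesis: the O–Si bond is cut last. The furanone (O1, C2 carbonyl, C3, C4–Br, C5, exocyclic C6–I) is an isomer of a 4-bromo-5-iodo-2-pyranone, so O1–C5 and C6–I are cut and O1–C6 and C5–I restored.
- The pyranone is cut at C4–Br and C5–I (back to the 4-hydroxy-2-pyranone), at O1–C6 (to an acyclic tert-butyl 3-oxo-4-ynoate) and at C3–C4 (aldol of a β-silyloxy ester with 3-(trimethylsilyl)propynal).
- Forward: the chain is joined by aldol addition and oxidation, the six-membered pyranone ring is closed by gold catalysis, the two halogens are installed, the ring is contracted to the five-membered furanone, and the silyl ether is removed.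
- Stereochemistry: the (R)-carbinol comes from Noyori hydrogenation of tert-butyl 3-oxohexanoate with (R)-BINAP and is carried as its silyl ether. The (E)-iodomethylidene geometry comes from anti iodolactonisation.

Key step: step 9

Remark: compounds 9, 10 and 11 are carried as mixtures of epimers at the centres that become trigonal in 12; only the silyloxy-bearing carbon matters and it is never touched.

**Step 1**
Reactants: 1 tert-butyl acetoacetate; 2 iodoethane
Product: 4 tert-butyl 3-oxohexanoate, via dianion of tert-butyl acetoacetate 3 (not isolated)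
Conditions: NaH, THF, 0 °C; n-BuLi, 0 °C; 2, 0 °C to rt; cold 1 M HCl quench
Reagents that add atoms: none
Why: Weiler dianion alkylation of an acetoacetate, in which the more basic terminal carbanion of the dianion is alkylated by iodoethane at C4 only.

**Step 2**
Reactants: 4 tert-butyl 3-oxohexanoate
Product: 5 tert-butyl (3R)-3-hydroxyhexanoate
Conditions: H2 (10 bar), RuCl2[(R)-BINAP] (0.5 mol %), MeOH, 50 °C
Reagents that add atoms: none
Why: Noyori asymmetric hydrogenation of a β-keto ester, in which the (R)-BINAP complex of divalent ruthenium reduces the chelated ketone on the face that gives the (R)-carbinol, as it does for simple 3-oxoalkanoates.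

**Step 3**
Reactants: 5 tert-butyl (3R)-3-hydroxyhexanoate
Product: 6 tert-butyl (3R)-3-(tert-butyldimethylsilyloxy)hexanoate
Conditions: TBSCl, imidazole, DMF, rt
Reagents that add atoms: tert-butyldimethylsilyl chloride, CC(C)(C)[Si](C)(C)Cl
Why: Standard silylation of a secondary alcohol with a silyl chloride and imidazole, giving an ether that withstands the base, oxidant, weak acid and Grignard reagent used later.

**Step 4**
Reactants: 6 tert-butyl (3R)-3-(tert-butyldimethylsilyloxy)hexanoate; 7 3-(trimethylsilyl)propynal
Product: 10 tert-butyl 2-[(1R)-1-(tert-butyldimethylsilyloxy)butyl]-3-hydroxypent-4-ynoate (mixture of C2/C3 diastereomers), via lithium ester enolate 8 (not isolated), via trimethylsilyl-alkynyl aldol adduct 9 (not isolated)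
Conditions: LiN(i-Pr)2 (commercial solution), THF, −78 °C; 7, −78 °C; then MeOH, K2CO3 (cat.), −78 to 0 °C
Reagents that add atoms: none
Why: Aldol addition of a lithium ester enolate to a non-enolisable ynal, followed in the same flask by base-catalysed methanolysis of the alkynyl C–Si bond; the β-silyloxy enolate is kept at −78 °C to suppress β-elimination, and the new C2 and C3 centres need no control because both become trigonal by step 6.

**Step 5**
Reactants: 10 tert-butyl 2-[(1R)-1-(tert-butyldimethylsilyloxy)butyl]-3-hydroxypent-4-ynoate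
Product: 11 tert-butyl 2-[(1R)-1-(tert-butyldimethylsilyloxy)butyl]-3-oxopent-4-ynoate (C2 epimers and enol form)
Conditions: Dess–Martin periodinane, CH2Cl2, 0 °C to rt
Reagents that add atoms: none
Why: Dess–Martin oxidation of a secondary propargylic alcohol to the ynone under near-neutral conditions that leave the silyl ether, the tert-butyl ester and the terminal alkyne untouched.

**Step 6**
Reactants: 11 tert-butyl 2-[(1R)-1-(tert-butyldimethylsilyloxy)butyl]-3-oxopent-4-ynoate
Product: 12 3-[(1R)-1-(tert-butyldimethylsilyloxy)butyl]-4-hydroxy-2H-pyran-2-one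
Conditions: (SPhos)AuNTf2 (5 mol %), MeNO2/AcOH (4:1 v/v), rt
Reagents that add atoms: none
Why: Gold-catalysed 6-endo-dig cyclisation of a tert-butyl 3-oxo-4-ynoate, in which the ester carbonyl oxygen attacks the alkyne carbon β to the ketone under activation by monovalent gold, isobutene is lost and protodeauration gives the 4-hydroxy-2-pyranone.

**Step 7**
Reactants: 12 3-[(1R)-1-(tert-butyldimethylsilyloxy)butyl]-4-hydroxy-2H-pyran-2-one
Product: 13 3-[(1R)-1-(tert-butyldimethylsilyloxy)butyl]-4-hydroxy-5-iodo-2H-pyran-2-one
Conditions: I2, KI, NaHCO3, THF/H2O, 0 °C to rt, dark; NaH2PO4 work-up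
Reagents that add atoms: iodine, II
Why: Electrophilic iodination of the pyranone enolate (halogenation of a vinylogous ester at its α-carbon), where C3 is already fully substituted and any iodine taken up there is returned by iodide, so iodine should settle on C5, the nucleophilic carbon of the O1–C6=C5 enol-ester unit.

**Step 8**
Reactants: 13 3-[(1R)-1-(tert-butyldimethylsilyloxy)butyl]-4-hydroxy-5-iodo-2H-pyran-2-one
Product: 14 4-bromo-3-[(1R)-1-(tert-butyldimethylsilyloxy)butyl]-5-iodo-2H-pyran-2-one
Conditions: Ph3PBr2 (commercial), Et3N, CH2Cl2, 0 °C to rt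
Reagents that add atoms: dibromotriphenylphosphorane, BrP(Br)(c1ccccc1)(c1ccccc1)c1ccccc1
Why: Deoxybromination of an enolised 1,3-dicarbonyl with Ph3PBr2 and base, in which O4 is activated as an oxyphosphonium and displaced by bromide through addition–elimination while Et3N keeps the medium free of HBr.

**Step 9**
Reactants: 14 4-bromo-3-[(1R)-1-(tert-butyldimethylsilyloxy)butyl]-5-iodo-2H-pyran-2-one
Product: 17 (5E)-4-bromo-3-[(1R)-1-(tert-butyldimethylsilyloxy)butyl]-5-(iodomethylidene)furan-2(5H)-one, via 5-chloromagnesio pyranone 15 (not isolated), via chloromagnesium enynoate 16 (not isolated)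
Conditions: i-PrMgCl·LiCl (1.05 equiv), THF, −78 °C; then I2 (1.1 equiv), THF, −78 to 0 °C, dark; aq. Na2S2O3 quench
Reagents that add atoms: iodine, II
Why: Proposed new method: iodine–magnesium exchange at C5 gives alkenylmagnesium 15, in which the C5–Mg bond lies anti to the C6–O1 bond across C5=C6, so the ring carboxylate is expelled in an anti β-elimination that cleaves O1–C6, forms the C5≡C6 triple bond and leaves enynoate 16 with carboxylate and ethynyl held cis by the former ring. Iodine then forms an iodonium ion on the terminal alkyne and the carboxylate oxygen opens it at the internal carbon C5 in a 5-exo-dig closure anti to iodine, which makes the O1–C5 bond and the furanone ring and places iodine trans to O1 and cis to C4. The closest known reaction types are the β-elimination ring opening of 3-metalated furans and benzofurans to alkynyl enolates or phenoxides and the anti iodolactonisation of 2-en-4-ynoic acids (carboxyl cis to alkynyl) to (E)-5-(1-iodoalkylidene)furanones. No stereocentre is formed; the silyloxy carbinol is a spectator and the (E) geometry follows from the anti addition. The step needs exchange at C5–I rather than at C4–Br or addition to the lactone, which the far faster exchange of alkenyl iodides with i-PrMgCl·LiCl at −78 °C should secure. It also needs 5-exo rather than 6-endo reclosure, which Markovnikov opening of the terminal-alkyne iodonium at its internal carbon should secure; a 6-endo closure would only return 14.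

**Step 10**
Reactants: 17 (5E)-4-bromo-3-[(1R)-1-(tert-butyldimethylsilyloxy)butyl]-5-(iodomethylidene)furan-2(5H)-one
Product: 18 (5E)-4-bromo-3-[(1R)-1-hydroxybutyl]-5-(iodomethylidene)furan-2(5H)-one
Conditions: HF·pyridine, THF, 0 °C to rt, dark
Reagents that add atoms: none
Why: Fluoride-mediated cleavage of the silyl ether under buffered acidic conditions, which should spare the base-sensitive bromo(iodomethylidene)furanone and neither ionise the carbinol nor isomerise the alkene.

**Compound list**
1 | tert-butyl acetoacetate | CC(=O)CC(=O)OC(C)(C)C | starting material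
2 | iodoethane | CCI | starting material
3 | sodium lithium dianion (dienolate) of tert-butyl acetoacetate | C=C(O[Li])C=C(O[Na])OC(C)(C)C | intermediate
4 | tert-butyl 3-oxohexanoate | CCCC(=O)CC(=O)OC(C)(C)C | intermediate
5 | tert-butyl (3R)-3-hydroxyhexanoate | CCC[C@@H](O)CC(=O)OC(C)(C)C | intermediate
6 | tert-butyl (3R)-3-(tert-butyldimethylsilyloxy)hexanoate | CCC[C@@H](O[Si](C)(C)C(C)(C)C)CC(=O)OC(C)(C)C | intermediate
7 | 3-(trimethylsilyl)propynal | C[Si](C)(C)C#CC=O | starting material
8 | lithium enolate of ester 6 | CCC[C@@H](O[Si](C)(C)C(C)(C)C)C=C(O[Li])OC(C)(C)C | intermediate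
9 | tert-butyl 2-[(1R)-1-(tert-butyldimethylsilyloxy)butyl]-3-hydroxy-5-(trimethylsilyl)pent-4-ynoate (C2/C3 diastereomers) | CCC[C@@H](O[Si](C)(C)C(C)(C)C)C(C(O)C#C[Si](C)(C)C)C(=O)OC(C)(C)C | intermediate
10 | tert-butyl 2-[(1R)-1-(tert-butyldimethylsilyloxy)butyl]-3-hydroxypent-4-ynoate (C2/C3 diastereomers) | CCC[C@@H](O[Si](C)(C)C(C)(C)C)C(C(O)C#C)C(=O)OC(C)(C)C | intermediate
11 | tert-butyl 2-[(1R)-1-(tert-butyldimethylsilyloxy)butyl]-3-oxopent-4-ynoate (C2 epimers) | CCC[C@@H](O[Si](C)(C)C(C)(C)C)C(C(=O)C#C)C(=O)OC(C)(C)C | intermediate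
12 | 3-[(1R)-1-(tert-butyldimethylsilyloxy)butyl]-4-hydroxy-2H-pyran-2-one | CCC[C@@H](O[Si](C)(C)C(C)(C)C)C1=C(O)C=COC1=O | intermediate
13 | 3-[(1R)-1-(tert-butyldimethylsilyloxy)butyl]-4-hydroxy-5-iodo-2H-pyran-2-one | CCC[C@@H](O[Si](C)(C)C(C)(C)C)C1=C(O)C(I)=COC1=O | intermediate
14 | 4-bromo-3-[(1R)-1-(tert-butyldimethylsilyloxy)butyl]-5-iodo-2H-pyran-2-one | CCC[C@@H](O[Si](C)(C)C(C)(C)C)C1=C(Br)C(I)=COC1=O | intermediate
15 | {4-bromo-3-[(1R)-1-(tert-butyldimethylsilyloxy)butyl]-2-oxo-2H-pyran-5-yl}magnesium chloride | CCC[C@@H](O[Si](C)(C)C(C)(C)C)C1=C(Br)C([Mg]Cl)=COC1=O | intermediate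
16 | chloromagnesium (2E)-3-bromo-2-[(1R)-1-(tert-butyldimethylsilyloxy)butyl]pent-2-en-4-ynoate (carboxylate cis to ethynyl) | CCC[C@@H](O[Si](C)(C)C(C)(C)C)/C(C(=O)O[Mg]Cl)=C(\Br)C#C | intermediate
17 | (5E)-4-bromo-3-[(1R)-1-(tert-butyldimethylsilyloxy)butyl]-5-(iodomethylidene)furan-2(5H)-one | CCC[C@@H](O[Si](C)(C)C(C)(C)C)C1=C(Br)/C(=C\I)OC1=O | intermediate
18 | (5E)-4-bromo-3-[(1R)-1-hydroxybutyl]-5-(iodomethylidene)furan-2(5H)-one | CCC[C@@H](O)C1=C(Br)/C(=C\I)OC1=O | target

**Totals**
Total step count: 10. Longest linear sequence: 10 steps (1 to 18).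

**Steps most likely to fail**

Step 9. The Grignard reagent may add to the lactone carbonyl or to C6 faster than it exchanges, the alkenylmagnesium may be protonated by the terminal alkyne it releases, or the carboxylate may reclose 6-endo and return the pyranone. The fallback reaches the same enynoic acid without the pyranone, by known reactions. It sets out from keto ester 11 and comes back to the route at 17. Deoxybromination of the enolised keto ester with Ph3PBr2/Et3N should give tert-butyl (2E)-3-bromo-2-[(1R)-1-(tert-butyldimethylsilyloxy)butyl]pent-2-en-4-ynoate F1, the isomer with ester and ethynyl cis, which would have to be separated from its geometric isomer because an acyclic substrate offers no control here. TMSOTf/2,6-lutidine should convert the tert-butyl ester into trimethylsilyl (2E)-3-bromo-2-[(1R)-1-(tert-butyldimethylsilyloxy)butyl]pent-2-en-4-ynoate F2. Aqueous work-up should hydrolyse this to (2E)-3-bromo-2-[(1R)-1-(tert-butyldimethylsilyloxy)butyl]pent-2-en-4-ynoic acid F3. I2/NaHCO3 in MeCN should then effect the known anti 5-exo-dig iodolactonisation to 17.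

Step 7. Iodine may be taken up irreversibly at the doubly activated C3 (ipso attack leading to a 3-iodo-2,4-dione) instead of C5, or the enolate may expel silanolate from the side chain. The fallback changes the order and the mode of halogenation. It sets out from 12 and comes back at 14. Ph3PBr2/Et3N should first give 4-bromo-3-[(1R)-1-(tert-butyldimethylsilyloxy)butyl]-2H-pyran-2-one F4, which has no enol, so its only electron-rich position is the enol-ester carbon C5. ICl in CH2Cl2 at −78 °C should add across C5=C6 to give 4-bromo-3-[(1R)-1-(tert-butyldimethylsilyloxy)butyl]-6-chloro-5-iodo-5,6-dihydro-2H-pyran-2-one F5, which is not isolated. Et3N should then eliminate HCl to give 14; this is the halogen addition–dehydrohalogenation sequence known for enol ethers and for 2-pyranone itself.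

Step 8. Displacement at the C4 oxygen, flanked by iodine and a branched silyloxyalkyl group, may be sluggish, activation may occur at the lactone oxygen, or traces of HBr may strip the silyl ether. The fallback separates activation from halide delivery. It sets out from 13 and comes back at 14. Tf2O/pyridine in CH2Cl2 at −78 °C should give 3-[(1R)-1-(tert-butyldimethylsilyloxy)butyl]-5-iodo-2-oxo-2H-pyran-4-yl trifluoromethanesulfonate F6. LiBr in THF/acetone at rt should then exchange the sulfonate for bromide by addition–elimination, the known halide exchange of vinylogous acyl sulfonates.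

**Further compounds**
F1 | step 9 | tert-butyl (2E)-3-bromo-2-[(1R)-1-(tert-butyldimethylsilyloxy)butyl]pent-2-en-4-ynoate | CCC[C@@H](O[Si](C)(C)C(C)(C)C)/C(C(=O)OC(C)(C)C)=C(\Br)C#C
F2 | step 9 | trimethylsilyl (2E)-3-bromo-2-[(1R)-1-(tert-butyldimethylsilyloxy)butyl]pent-2-en-4-ynoate | CCC[C@@H](O[Si](C)(C)C(C)(C)C)/C(C(=O)O[Si](C)(C)C)=C(\Br)C#C
F3 | step 9 | (2E)-3-bromo-2-[(1R)-1-(tert-butyldimethylsilyloxy)butyl]pent-2-en-4-ynoic acid | CCC[C@@H](O[Si](C)(C)C(C)(C)C)/C(C(=O)O)=C(\Br)C#C
F4 | step 7 | 4-bromo-3-[(1R)-1-(tert-butyldimethylsilyloxy)butyl]-2H-pyran-2-one | CCC[C@@H](O[Si](C)(C)C(C)(C)C)C1=C(Br)C=COC1=O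
F5 | step 7 | 4-bromo-3-[(1R)-1-(tert-butyldimethylsilyloxy)butyl]-6-chloro-5-iodo-5,6-dihydro-2H-pyran-2-one | CCC[C@@H](O[Si](C)(C)C(C)(C)C)C1=C(Br)C(I)C(Cl)OC1=O
F6 | step 8 | 3-[(1R)-1-(tert-butyldimethylsilyloxy)butyl]-5-iodo-2-oxo-2H-pyran-4-yl trifluoromethanesulfonate | CCC[C@@H](O[Si](C)(C)C(C)(C)C)C1=C(OS(=O)(=O)C(F)(F)F)C(I)=COC1=O
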